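**Retrosynthetic overview**
1. The last bond made is aryl C7–CH2. The target splits into the free 4,6-dihydroxy-dihydrobenzofuran ketone, whose only aromatic C–H is C7, and a 3-(dimethylaminomethyl)pyrone that acts as a latent 3-methylidene-pyran-2,4-dione.
2. Pyrone half: the Mannich base comes from 6-ethyl-4-hydroxy-5-methyl-2-pyrone and [Me2N=CH2]I. The pyrone ring comes from the silyl enol ether of pentan-3-one and malonyl dichloride.
3. Benzofuran half: the dihydrofuran ring and C2 (R) come from an enantioselective Pd Heck/Tsuji–Trost annulation of an o-bromophenol with isoprene.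
4. The bromophenol comes from resorcinol by bis-MOM protection, lithiation between the two OMOM groups, acylation with the Weinreb amide of (R)-2-methylbutanoic acid, Ir C–H borylation/oxidation para to the ketone, then NBS.
5. Ring order: the benzene ring is bought. The dihydrofuran ring (step 6) and the pyrone ring (step 9) are closed in separate branches, and the final coupling closes no ring.

Assumption: (R)-2-methylbutanoic acid (≥98% ee) is bought as such, and the TY-Phos antipode used in step 6 is the one that converts 4-acetyl-2-bromophenol and isoprene into (R)-tremetone.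

**Fragment A (benzofuran half)**

Step 1
Reactants: 1 (2R)-2-methylbutanoic acid
Product: 3 (2R)-N-methoxy-N,2-dimethylbutanamide, via acyl imidazolide 2 (not isolated)
Conditions: CDI (1.1 equiv), CH2Cl2, 0 °C → rt, 1 h; then MeNH(OMe)·HCl (1.2 equiv), rt, 12 h
Reagents that add atoms: N,O-dimethylhydroxylamine hydrochloride, CNOC.Cl; 1,1'-carbonyldiimidazole, O=C(n1ccnc1)n1ccnc1 (imidazolyl of 2 only)
Why: This is a Weinreb amide synthesis through the acyl imidazolide without added base, so no ketene or enolate forms and the purchased (R) centre is carried through unchanged.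

Step 2
Reactants: 4 resorcinol (benzene-1,3-diol)
Product: 5 1,3-bis(methoxymethoxy)benzene
Conditions: NaH (2.4 equiv), MOMCl (2.4 equiv), DMF, 0 °C → rt
Reagents that add atoms: chloromethyl methyl ether, COCCl
Why: Williamson-type O-alkylation of the bis-phenoxide installs two MOM acetals that protect the phenols and later act together as ortho-directing groups.

Step 3
Reactants: 5 1,3-bis(methoxymethoxy)benzene; 3 (2R)-N-methoxy-N,2-dimethylbutanamide
Product: 8 (2R)-1-[2,6-bis(methoxymethoxy)phenyl]-2-methylbutan-1-one, via aryllithium 6 (not isolated), via tetrahedral lithium adduct 7 (not isolated)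
Conditions: n-BuLi (1.1 equiv), THF, 0 °C → rt, 1.5 h; then 3, −78 → 0 °C; cold sat. aq. NH4Cl
Reagents that add atoms: n-butyllithium, [Li]CCCC (lithium of 6 and 7 only)
Why: Directed ortho-metalation occurs only at C2 between the two chelating OMOM groups, and the Weinreb ketone synthesis rests at chelate 7 until the cold quench, so there is neither over-addition nor enolisation of the (R) α-centre.

Step 4
Reactants: 8 (2R)-1-[2,6-bis(methoxymethoxy)phenyl]-2-methylbutan-1-one
Product: 10 (2R)-1-[4-hydroxy-2,6-bis(methoxymethoxy)phenyl]-2-methylbutan-1-one, via aryl pinacol boronate 9 (not isolated)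
Conditions: [Ir(OMe)(cod)]2 (1.5 mol %), 4,4'-di-tert-butyl-2,2'-bipyridine (3 mol %), B2pin2 (1.0 equiv), THF, 80 °C, 16 h; evaporate; then NaBO3·4H2O (3 equiv), THF/H2O 1:1, rt, 2 h
Reagents that add atoms: bis(pinacolato)diboron, CC1(C)OB(OC1(C)C)B1OC(C)(C)C(C)(C)O1 (Bpin of 9 only); sodium perborate tetrahydrate, [Na+].[O-]OB=O.O.O.O.O (phenol oxygen)
Why: Sterically governed Hartwig–Miyaura C–H borylation of this 1,2,3-trisubstituted arene reaches only the C–H para to the ketone, the sole position without an ortho substituent, and mild perborate oxidation of the C–B bond places the third oxygen there.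

Step 5
Reactants: 10 (2R)-1-[4-hydroxy-2,6-bis(methoxymethoxy)phenyl]-2-methylbutan-1-one
Product: 11 (2R)-1-[3-bromo-4-hydroxy-2,6-bis(methoxymethoxy)phenyl]-2-methylbutan-1-one
Conditions: NBS (1.0 equiv), MeCN, −20 → 0 °C, dark
Reagents that add atoms: N-bromosuccinimide, O=C1CCC(=O)N1Br
Why: In this electrophilic aromatic bromination the para position of the phenol is blocked and the two ortho positions are equivalent by symmetry, so one equivalent of NBS at low temperature gives a single monobromide.

Step 6
Reactants: 11 (2R)-1-[3-bromo-4-hydroxy-2,6-bis(methoxymethoxy)phenyl]-2-methylbutan-1-one; 12 isoprene (2-methylbuta-1,3-diene)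
Product: 13 (2R)-1-[(2R)-4,6-bis(methoxymethoxy)-2-(prop-1-en-2-yl)-2,3-dihydro-1-benzofuran-5-yl]-2-methylbutan-1-one
Conditions: Pd2(dba)3·CHCl3 (5 mol %), TY-Phos (12 mol %), PhONa (2 equiv), 12 (5 equiv), CH2Cl2, 40 °C, sealed tube
Reagents that add atoms: none
Why: In this enantioselective Larock-type heteroannulation (Heck/Tsuji–Trost cascade), oxidative addition, carbopalladation at the terminal carbon of the less substituted alkene of isoprene and ligand-controlled 5-exo allylic C–O closure set C2 as R in the same sense as for (R)-tremetone, and since only the OH para to the ketone is free the ring oxygen can end up only there.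

Step 7
Reactants: 13 (2R)-1-[(2R)-4,6-bis(methoxymethoxy)-2-(prop-1-en-2-yl)-2,3-dihydro-1-benzofuran-5-yl]-2-methylbutan-1-one
Product: 14 (2R)-1-[(2R)-4,6-dihydroxy-2-(prop-1-en-2-yl)-2,3-dihydro-1-benzofuran-5-yl]-2-methylbutan-1-one
Conditions: HCl (1.25 M in MeOH, catalytic in acid), 0 °C → rt, monitored by TLC
Reagents that add atoms: none
Why: Acid-catalysed acetal exchange (MOM cleavage) is accelerated by hydrogen bonding of each freed phenol to the ortho ketone and runs at or below room temperature, where the inductively deactivated isopropenyl group, the allylic C2–O bond and the α-centre of the strongly conjugated ketone stay intact.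

**Fragment B (pyrone half)**

Step 8
Reactants: 15 pentan-3-one
Product: 16 (Z)-trimethyl(pent-2-en-3-yloxy)silane (Z major, the E/Z mixture is used)
Conditions: TMSOTf (1.1 equiv), Et3N (1.3 equiv), CH2Cl2, 0 °C, 1 h; pentane extraction, distillation
Reagents that add atoms: trimethylsilyl triflate, C[Si](C)(C)OS(=O)(=O)C(F)(F)F
Why: Soft enolisation and O-silylation of a symmetric ketone can give only one regioisomer, and the alkene geometry is erased in the next step.

Step 9
Reactants: 16 (Z)-trimethyl(pent-2-en-3-yloxy)silane; 17 malonyl dichloride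
Product: 19 6-ethyl-4-hydroxy-5-methyl-2H-pyran-2-one, via diketo acid chloride 18 (not isolated)
Conditions: 17 (1.0 equiv), Et2O, −78 °C → rt, overnight; product crystallises
Reagents that add atoms: none
Why: In the Effenberger pyrone synthesis one acid chloride end C-acylates the silyl enol ether and the other end is then O-acylated by the enolised ketone, which after tautomerisation places Me at C5 and Et at C6 of the 4-hydroxy-2-pyrone.

Step 10
Reactants: 19 6-ethyl-4-hydroxy-5-methyl-2H-pyran-2-one; 20 N,N-dimethylmethyleneiminium iodide ([Me2N=CH2]I, Eschenmoser's salt)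
Product: 21 3-[(dimethylamino)methyl]-6-ethyl-4-hydroxy-5-methyl-2H-pyran-2-one
Conditions: 20 (1.1 equiv), CH2Cl2, 0 °C → rt, 2 h; aq. NaHCO3 wash, CH2Cl2 extraction; stored cold and used within a day
Reagents that add atoms: none
Why: In this Mannich reaction C3, the only nucleophilic C–H of the pyrone, attacks the preformed iminium ion quickly under aprotic conditions, so no free formaldehyde is present and methylene-bis-pyrone formation is suppressed.

**Union of fragments A and B**

Step 11
Reactants: 14 (2R)-1-[(2R)-4,6-dihydroxy-2-(prop-1-en-2-yl)-2,3-dihydro-1-benzofuran-5-yl]-2-methylbutan-1-one; 21 3-[(dimethylamino)methyl]-6-ethyl-4-hydroxy-5-methyl-2H-pyran-2-one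
Product: 23 3-({(2R)-4,6-dihydroxy-5-[(2R)-2-methylbutanoyl]-2-(prop-1-en-2-yl)-2,3-dihydro-1-benzofuran-7-yl}methyl)-6-ethyl-4-hydroxy-5-methyl-2H-pyran-2-one, via methylidene pyrandione 22 (not isolated)
Conditions: 14 (1.0 equiv), 21 (1.2 equiv, added in portions over 2 h), 1,4-dioxane, 90 °C, slow N2 sweep
Reagents that add atoms: none
Why: Thermal retro-Michael loss of dimethylamine gives the quinone-methide-like acceptor 22, which the only free aromatic carbon (C7, ortho/para to three oxygens and meta to the acyl group) captures in a Michael/Friedel–Crafts alkylation followed by re-aromatisation, without touching either stereocentre.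

**Compound list**
1 | (2R)-2-methylbutanoic acid | CC[C@@H](C)C(=O)O | starting material
2 | 1-[(2R)-2-methylbutanoyl]imidazole | CC[C@@H](C)C(=O)n1ccnc1 | intermediate
3 | (2R)-N-methoxy-N,2-dimethylbutanamide | CC[C@@H](C)C(=O)N(C)OC | intermediate
4 | resorcinol | Oc1cccc(O)c1 | starting material
5 | 1,3-bis(methoxymethoxy)benzene | COCOc1cccc(OCOC)c1 | intermediate
6 | [2,6-bis(methoxymethoxy)phenyl]lithium | [Li]c1c(OCOC)cccc1OCOC | intermediate
7 | lithium (2R)-1-[2,6-bis(methoxymethoxy)phenyl]-1-[methoxy(methyl)amino]-2-methylbutan-1-olate (C1 undefined) | CC[C@@H](C)C(O[Li])(N(C)OC)c1c(OCOC)cccc1OCOC | intermediate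
8 | (2R)-1-[2,6-bis(methoxymethoxy)phenyl]-2-methylbutan-1-one | CC[C@@H](C)C(=O)c1c(OCOC)cccc1OCOC | intermediate
9 | (2R)-1-[2,6-bis(methoxymethoxy)-4-(4,4,5,5-tetramethyl-1,3,2-dioxaborolan-2-yl)phenyl]-2-methylbutan-1-one | CC[C@@H](C)C(=O)c1c(OCOC)cc(B2OC(C)(C)C(C)(C)O2)cc1OCOC | intermediate
10 | (2R)-1-[4-hydroxy-2,6-bis(methoxymethoxy)phenyl]-2-methylbutan-1-one | CC[C@@H](C)C(=O)c1c(OCOC)cc(O)cc1OCOC | intermediate
11 | (2R)-1-[3-bromo-4-hydroxy-2,6-bis(methoxymethoxy)phenyl]-2-methylbutan-1-one | CC[C@@H](C)C(=O)c1c(OCOC)cc(O)c(Br)c1OCOC | intermediate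
12 | isoprene | C=CC(C)=C | starting material
13 | (2R)-1-[(2R)-4,6-bis(methoxymethoxy)-2-(prop-1-en-2-yl)-2,3-dihydro-1-benzofuran-5-yl]-2-methylbutan-1-one | C=C(C)[C@H]1Cc2c(OCOC)c(C(=O)[C@H](C)CC)c(OCOC)cc2O1 | intermediate
14 | (2R)-1-[(2R)-4,6-dihydroxy-2-(prop-1-en-2-yl)-2,3-dihydro-1-benzofuran-5-yl]-2-methylbutan-1-one | C=C(C)[C@H]1Cc2c(O)c(C(=O)[C@H](C)CC)c(O)cc2O1 | intermediate
15 | pentan-3-one | CCC(=O)CC | starting material
16 | (Z)-trimethyl(pent-2-en-3-yloxy)silane | C/C=C(\O[Si](C)(C)C)CC | intermediate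
17 | malonyl dichloride | O=C(Cl)CC(=O)Cl | starting material
18 | 4-methyl-3,5-dioxoheptanoyl chloride | CCC(=O)C(C)C(=O)CC(=O)Cl | intermediate
19 | 6-ethyl-4-hydroxy-5-methyl-2H-pyran-2-one | CCc1oc(=O)cc(O)c1C | intermediate
20 | N,N-dimethylmethyleneiminium iodide | C[N+](C)=C.[I-] | starting material
21 | 3-[(dimethylamino)methyl]-6-ethyl-4-hydroxy-5-methyl-2H-pyran-2-one | CCc1oc(=O)c(CN(C)C)c(O)c1C | intermediate
22 | 6-ethyl-5-methyl-3-methylidenepyran-2,4-dione | C=C1C(=O)OC(CC)=C(C)C1=O | intermediate
23 | 3-({(2R)-4,6-dihydroxy-5-[(2R)-2-methylbutanoyl]-2-(prop-1-en-2-yl)-2,3-dihydro-1-benzofuran-7-yl}methyl)-6-ethyl-4-hydroxy-5-methyl-2H-pyran-2-one | C=C(C)[C@H]1Cc2c(O)c(C(=O)[C@H](C)CC)c(O)c(Cc3c(O)c(C)c(CC)oc3=O)c2O1 | target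

**Totals**
Total step count: 11.
Longest linear sequence: 7 steps, either 2 → 3 → 4 → 5 → 6 → 7 → 11 or, of equal length, 1 → 3 → 4 → 5 → 6 → 7 → 11.

**Three steps most likely to fail**

Step 6. The bromide is electron-rich and flanked by two ortho oxygens, so oxidative addition may be slow. Zerovalent palladium can also re-ionise the allyl aryl ether product and erode the ee.

The fallback sets out from 11 and comes back at 13.
- Stille coupling of 11 with tributyl(3-methylbut-2-enyl)stannane (Pd(PPh3)4, DMF, 100 °C) gives the ortho-prenylphenol F1.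
- TBSCl/imidazole in DMF gives the silyl ether F2.
- Shi epoxidation uses the enantiomer of the fructose-derived ketone, made from L-sorbose (KHSO5 as 2KHSO5·KHSO4·K2SO4, K2CO3, MeCN/dimethoxymethane/aqueous buffer, 0 °C). It gives the (S)-epoxide F3.
- TBAF in THF at 0 °C frees the phenoxide, which opens the epoxide 5-exo at the secondary carbon with inversion. This gives the (R)-configured tertiary alcohol F4.
- Burgess reagent (toluene, 70 °C) dehydrates F4 towards a methyl group to give 13.

Step 11. Acceptor 22 may oligomerise. It may also be caught by pyrone 19 formed through retro-Mannich cleavage, which gives the methylene-bis-pyrone instead of the cross product.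

The fallback sets out from 14 together with 19 and comes back at 23, with the roles of the two halves reversed.
- 14 is aminomethylated at C7 with 20 (CH2Cl2, rt, NaHCO3 wash) to give the benzofuran Mannich base F5.
- Heating F5 with 19 (1.5 equiv) in toluene at 95 °C expels the amine to give the ortho-quinone methide F6.
- The more acidic and more nucleophilic C3 of 19 adds to F6 in a Michael fashion to give 23.

Step 3. The di-ortho-substituted aryllithium may add slowly to the α-branched Weinreb amide. It could instead deprotonate the amide or trigger loss of formaldehyde from the N-methoxy group.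

The fallback sets out from 3 together with aryllithium 6 made from 5, and comes back at 8.
- 3 is reduced with LiAlH4 (Et2O, −78 °C) to (2R)-2-methylbutanal F7, which is kept cold as an ether solution.
- F7 is added at once to 6 at −78 °C to give the benzylic carbinol F8 as a mixture of C1 epimers.
- Dess–Martin periodinane buffered with NaHCO3 (CH2Cl2, 0 °C) oxidises both epimers to 8 without touching the α-centre.

**Further compounds**
F1 | step 6 | (2R)-1-[4-hydroxy-2,6-bis(methoxymethoxy)-3-(3-methylbut-2-en-1-yl)phenyl]-2-methylbutan-1-one | CC[C@@H](C)C(=O)c1c(OCOC)cc(O)c(CC=C(C)C)c1OCOC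
F2 | step 6 | (2R)-1-[4-(tert-butyldimethylsilyloxy)-2,6-bis(methoxymethoxy)-3-(3-methylbut-2-en-1-yl)phenyl]-2-methylbutan-1-one | CC[C@@H](C)C(=O)c1c(OCOC)cc(O[Si](C)(C)C(C)(C)C)c(CC=C(C)C)c1OCOC
F3 | step 6 | (2R)-1-[4-(tert-butyldimethylsilyloxy)-3-{[(2S)-3,3-dimethyloxiran-2-yl]methyl}-2,6-bis(methoxymethoxy)phenyl]-2-methylbutan-1-one | CC[C@@H](C)C(=O)c1c(OCOC)cc(O[Si](C)(C)C(C)(C)C)c(C[C@@H]2OC2(C)C)c1OCOC
F4 | step 6 | (2R)-1-[(2R)-2-(2-hydroxypropan-2-yl)-4,6-bis(methoxymethoxy)-2,3-dihydro-1-benzofuran-5-yl]-2-methylbutan-1-one | CC(C)(O)[C@H]1Cc2c(OCOC)c(C(=O)[C@H](C)CC)c(OCOC)cc2O1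
F5 | step 11 | (2R)-1-[(2R)-7-[(dimethylamino)methyl]-4,6-dihydroxy-2-(prop-1-en-2-yl)-2,3-dihydro-1-benzofuran-5-yl]-2-methylbutan-1-one | C=C(C)[C@H]1Cc2c(O)c(C(=O)[C@H](C)CC)c(O)c(CN(C)C)c2O1
F6 | step 11 | (2R)-4-hydroxy-5-[(2R)-2-methylbutanoyl]-7-methylidene-2-(prop-1-en-2-yl)-2,3-dihydro-1-benzofuran-6(7H)-one | C=C(C)[C@H]1CC2=C(O1)C(=C)C(=O)C(C(=O)[C@H](C)CC)=C2O
F7 | step 3 | (2R)-2-methylbutanal | CC[C@@H](C)C=O
F8 | step 3 | (2R)-1-[2,6-bis(methoxymethoxy)phenyl]-2-methylbutan-1-ol (both C1 epimers) | CC[C@@H](C)C(O)c1c(OCOC)cccc1OCOC
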